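A small charge of catalyst, 2.5 mM, stood in the grey flask against 0.50 M of starting material, with the gas held at 200 mM.

| flask | starting material | gas | catalyst | temperature | remark | time |
|---|---|---|---|---|---|---|
| grey | 0.50 M | 200 mM (held) | 2.5 mM | 50 °C | the very flask that is asked about, followed so far |  |
| blue | 0.50 M | 200 mM (held) | 2.5 mM | 35 °C | run made earlier |  |
| flask | 0.50 M | 200 mM (held) | 2.5 mM | 50 °C |  | 20 min |

- grey (time / min: target / %, starting material / %): 4.00: 19.4, 39.2; 8.00: 21.1, 13.9; 12.0: 20.4, 10.3; 15.0: 18.0, 8.9
- blue (time / min: target / %, starting material / %): 8.00: 35.6, 19.6; 15.0: 36.0, 7.4; 25.0: 32.6, 6.2; 30.0: 31.3, 6.3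

(readings scatter by 0.5 percentage points)

- what is taken out of target is counted as made
- the numbers in the tables scatter by 0.5 percentage points (one standard deviation)
- at the start none of the gas is in solution
- additions bring no volume worth counting

- west: change nothing and wait 10 min more
- north-east: at 20 min take out 90 % of the target then present, then wait 10 min
- north: at 20 min raise the temperature by 20 K, then wait 10 min
- east: at 20 min add catalyst, 50.0 % of the amount charged, then wait 10 min

- target, in percent of the starting material first charged, at 20 min
- what to do for the largest gain in target; "none" if nothing gains more than 2 percentage points (west / north-east / north / east / none)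
- target present, with what was taken out counted in, in percent of the starting material first charged, after west
- target present, with what was taken out counted in, in percent of the starting material first charged, after north

This is my note for the bench. At 15.0 min the grey flask held 18.0 % target and 8.9 % starting material. Target had already passed its highest reading, 21.1 % at 8.00 min. Between those two readings it fell at 0.0227 min⁻¹. I called this λ, the share of target lost each minute after the peak, and treated it as a pseudo-first-order constant.

Carried on from the last reading, λ gave me 16.1 % at 20 min. After 10 min more it gave 12.8 %, so I advised against simply waiting. I also advised against heating. The blue run at 35 °C faded at 0.00933 min⁻¹, slower than the grey run at 50 °C.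

The forecast gave 16.5 % at 20 min, 13.2 % after west and 7.5 % after north. It chose north-east: “Removing 90% protects the target from decay”. Its figure for 20 min stood slightly above mine.

The flask gave 15.7 % at 20 min, 12.6 % after west and 3.50 % after north. The best option was north-east, with a gain of 7.5 percentage points.

    starting material + partner ⇌ target (K = 12.1 M⁻¹, k = 0.110 M⁻¹ s⁻¹, Ea = 51.0 kJ mol⁻¹, ΔH = −42.0 kJ mol⁻¹)
    starting material + partner ⇌ isomer of the product (K = 13.0 M⁻¹, k = 0.0552 M⁻¹ s⁻¹, Ea = 62.0 kJ mol⁻¹, ΔH = −40.0 kJ mol⁻¹)
    target + catalyst ⇌ isomer of the product + catalyst, rate k3*[catalyst]*[target] forward; the back reaction follows from the equilibrium constant (k = 1.06 M⁻¹ s⁻¹, Ea = 44.0 kJ mol⁻¹)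
    gas ⇌ partner, rate k4*(csat - [partner]) (kL = 0.00788 s⁻¹)
    2 partner → homo dimer (k = 0.00508 M⁻¹ s⁻¹, Ea = 52.0 kJ mol⁻¹)
    starting material + target → side product (k = 0.0144 M⁻¹ s⁻¹, Ea = 79.0 kJ mol⁻¹)
    (constants at 50 °C)

Applied to 15.7 %, λ over 10 min gave 12.5 %, and the flask gave 12.6 %. The scheme has a step from starting material + target to side product, so I took λ as first order in starting material. A neighbour flask was charged with 0.20 M of starting material, and at 20 min it kept 12.1 % of that charge as starting material. Scaled from the concentration of starting material in the asked flask at 20 min to the concentration in the neighbour flask, λ became 0.0142 min⁻¹. By this reckoning the fade half-life, ln(2)/λ, was 30.5 min in the asked flask and 48.8 min in the neighbour flask. The neighbour flask held 24.3 % target at 20 min.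

The readings stem from a simulated flask for substances that don't exist, and the scatter is random.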